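With the carbocycle numbered from C1 (bearing the exocyclic methylene) through C5 (CHMe), C6 (CHOAc), C7/C8 (lactone fusion) and C10/C11 (epoxide) to C14 (carbinol), the 14-membered ring is disconnected between the methylene C13 and the allylic carbinol C14: the C1(=CH2)–C14H(OH) unit is the retron of an alkyl metal adding to a 2-alkylacrolein. The key step, a cobalt-catalysed, chromium(II)-mediated, ligand-controlled addition of a C13 alkylchromium to the C14 enal, closes the macrocycle and sets the C14 carbinol in one operation. Its precursor is an open-chain ω-halo enal already carrying the cis-fused α-methylene-γ-butyrolactone (from an indium allylation/lactonisation joining two fragments), the C6 acetate and the E-C10=C11 alkene; Shi epoxidation completes the synthesis.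

Key step: step 14

Remark (assumptions): compounds 1, 2, 5, 9 and 13 are taken as commercially available. C15 is the exocyclic methylene carbon on C1; C16, C17 and C18 are the lactone α-carbon, its methylene and the carbonyl carbon. The (S)-ligand in step 14 is a first choice; its antipode is used if it favours the wrong face.

Step 1
Reactants: 1 benzyloxyacetaldehyde; 2 cis-2-butene
Product: 4 (2R,3S)-1-(benzyloxy)-3-methylpent-4-en-2-ol, via crotylborane 3 (not isolated)
Conditions: 2, n-BuLi, KOt-Bu, THF, −78 to −45 °C; (+)-Ipc2BOMe [from (−)-α-pinene], −78 °C; BF3·OEt2; 1, −78 °C; NaOH, H2O2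
Reagents that add atoms: none
Why: Brown asymmetric crotylboration through a chair Zimmerman–Traxler transition state, in which the (Z)-crotyl geometry gives the syn C5-methyl/C6-hydroxyl pair and the (−)-α-pinene-derived Ipc groups direct attack to the Re face of 1, should set C6 (2R) and C5 (3S).

Step 2
Reactants: 4 (2R,3S)-1-(benzyloxy)-3-methylpent-4-en-2-ol; 5 tert-butyldimethyl(pent-4-en-1-yloxy)silane
Product: 6 (2R,3S,4E)-1-(benzyloxy)-8-[(tert-butyldimethylsilyl)oxy]-3-methyloct-4-en-2-ol
Conditions: Hoveyda–Grubbs II (5 mol %), 5 (3 equiv), CH2Cl2, 40 °C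
Reagents that add atoms: none
Why: Olefin cross-metathesis of the branched terminal alkene with an excess of the unhindered partner should add C3–C14 without touching a stereocentre; the E/Z ratio is irrelevant because the alkene is hydrogenated next.

Step 3
Reactants: 6 (2R,3S,4E)-1-(benzyloxy)-8-[(tert-butyldimethylsilyl)oxy]-3-methyloct-4-en-2-ol
Product: 7 (2R,3S)-8-[(tert-butyldimethylsilyl)oxy]-3-methyloctane-1,2-diol
Conditions: H2 (1 atm), Pd(OH)2/C, EtOAc, rt
Reagents that add atoms: none
Why: Heterogeneous hydrogenation should saturate the alkene and hydrogenolyse the benzyl ether in one operation, while the TBS ether survives in a neutral aprotic solvent.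

Step 4
Reactants: 7 (2R,3S)-8-[(tert-butyldimethylsilyl)oxy]-3-methyloctane-1,2-diol
Product: 8 (2R,3S)-8-[(tert-butyldimethylsilyl)oxy]-2-hydroxy-3-methyloctanal
Conditions: TEMPO (10 mol %), PhI(OAc)2, CH2Cl2, rt; used crude
Reagents that add atoms: none
Why: TEMPO/PhI(OAc)2 oxidation is selective for the primary hydroxyl of a 1,2-diol and stops at the aldehyde without water; the α-hydroxy aldehyde (partly a hemiacetal dimer) should not epimerise at C6 under these non-basic conditions.

Step 5
Reactants: 9 tert-butyl(but-3-yn-1-yloxy)dimethylsilane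
Product: 11 (3E)-6-[(tert-butyldimethylsilyl)oxy]-4-methylhex-3-en-1-ol, via alkenylalane 10 (not isolated)
Conditions: Me3Al, Cp2ZrCl2 (cat.), CH2Cl2, 0 °C to rt; n-BuLi, THF, −78 °C; ethylene oxide, −78 to 0 °C
Reagents that add atoms: trimethylaluminium (C[Al](C)C); ethylene oxide (C1CO1)
Why: Negishi zirconium-catalysed methylalumination adds Me and Al syn across the alkyne with Al terminal, and the derived alanate opens ethylene oxide with retention, which should fix the E-trisubstituted C10=C11 alkene.

Step 6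
Reactants: 11 (3E)-6-[(tert-butyldimethylsilyl)oxy]-4-methylhex-3-en-1-ol
Product: 12 (3E)-6-[(tert-butyldimethylsilyl)oxy]-4-methylhex-3-enal
Conditions: DMP, NaHCO3, CH2Cl2, 0 °C; used at once
Reagents that add atoms: none
Why: Buffered Dess–Martin oxidation should give the β,γ-unsaturated aldehyde without acid- or base-mediated migration of the alkene into conjugation.

Step 7
Reactants: 12 (3E)-6-[(tert-butyldimethylsilyl)oxy]-4-methylhex-3-enal; 13 methyl propiolate
Product: 15 methyl (5E)-8-[(tert-butyldimethylsilyl)oxy]-3-hydroxy-6-methyl-2-methylideneoct-5-enoate (racemic at C3), via vinylalane 14 (not isolated)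
Conditions: DIBAL-H, NMO, THF, 0 °C; 13; then 12, 0 °C to rt
Reagents that add atoms: none
Why: Vinylalumination (hydroalumination of the propiolate to the α-aluminoacrylate, then carbonyl addition) should give the Morita–Baylis–Hillman-type adduct quickly and without the amine base that would isomerise 12; the racemic carbinol centre is destroyed in step 8.

Step 8
Reactants: 15 methyl (5E)-8-[(tert-butyldimethylsilyl)oxy]-3-hydroxy-6-methyl-2-methylideneoct-5-enoate
Product: 16 methyl (2Z,5E)-8-bromo-2-(bromomethyl)-6-methylocta-2,5-dienoate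
Conditions: Ph3PBr2 (2.5 equiv), CH2Cl2, 0 °C to rt
Reagents that add atoms: dibromotriphenylphosphorane (BrP(Br)(c1ccccc1)(c1ccccc1)c1ccccc1)
Why: Ph3PBr2 should convert the allylic alcohol by SN2′ bromination into the thermodynamically preferred (Z)-2-(bromomethyl)enoate and, in the same operation, the primary TBS ether directly into the primary bromide (bromination of a silyl ether).

Step 9
Reactants: 8 (2R,3S)-8-[(tert-butyldimethylsilyl)oxy]-2-hydroxy-3-methyloctanal; 16 methyl (2Z,5E)-8-bromo-2-(bromomethyl)-6-methylocta-2,5-dienoate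
Product: 18 (4S,5R)-4-[(2E)-5-bromo-3-methylpent-2-en-1-yl]-5-[(1R,2S)-7-[(tert-butyldimethylsilyl)oxy]-1-hydroxy-2-methylheptyl]-3-methylideneoxolan-2-one, via hydroxy ester 17 (not isolated)
Conditions: In powder, THF/H2O (1:1), rt; then PPTS (cat.), toluene, 50 °C
Reagents that add atoms: none
Why: Indium-mediated Barbier allylation in water followed by lactonisation: the allylindium reacts at C8 through a chair transition state in which the C9 chain, cis to the CH2–In terminus, gives the 7,8-syn adduct (cis-lactone), while chelation of In(III) by the aldehyde oxygen and the free C6 hydroxyl directs attack anti to the C5 branch (6,7-syn), which should set C7 (R) and C8 (S); the alkyl bromide is inert to indium and the γ-lactone closes through O7 in preference to a δ-lactone through O6.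

Step 10
Reactants: 18 (4S,5R)-4-[(2E)-5-bromo-3-methylpent-2-en-1-yl]-5-[(1R,2S)-7-[(tert-butyldimethylsilyl)oxy]-1-hydroxy-2-methylheptyl]-3-methylideneoxolan-2-one
Product: 19 (1R,2S)-1-[(2R,3S)-3-[(2E)-5-bromo-3-methylpent-2-en-1-yl]-4-methylidene-5-oxooxolan-2-yl]-7-[(tert-butyldimethylsilyl)oxy]-2-methylheptyl acetate
Conditions: Ac2O, pyridine, DMAP (cat.), CH2Cl2, 0 °C to rt
Reagents that add atoms: acetic anhydride (CC(=O)OC(C)=O)
Why: DMAP-catalysed acetylation should esterify the only free hydroxyl (C6).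

Step 11
Reactants: 19 (1R,2S)-1-[(2R,3S)-3-[(2E)-5-bromo-3-methylpent-2-en-1-yl]-4-methylidene-5-oxooxolan-2-yl]-7-[(tert-butyldimethylsilyl)oxy]-2-methylheptyl acetate
Product: 20 (1R,2S)-1-[(2R,3S)-3-[(2E)-5-bromo-3-methylpent-2-en-1-yl]-4-methylidene-5-oxooxolan-2-yl]-7-hydroxy-2-methylheptyl acetate
Conditions: HF·pyridine, pyridine, THF, 0 °C to rt
Reagents that add atoms: none
Why: Buffered fluoride desilylation should remove the primary TBS ether without touching the acetate, the lactone or the alkyl bromide.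

Step 12
Reactants: 20 (1R,2S)-1-[(2R,3S)-3-[(2E)-5-bromo-3-methylpent-2-en-1-yl]-4-methylidene-5-oxooxolan-2-yl]-7-hydroxy-2-methylheptyl acetate
Product: 21 (1R,2S)-1-[(2R,3S)-3-[(2E)-5-bromo-3-methylpent-2-en-1-yl]-4-methylidene-5-oxooxolan-2-yl]-2-methyl-7-oxoheptyl acetate
Conditions: DMP, NaHCO3, CH2Cl2, rt
Reagents that add atoms: none
Why: Dess–Martin oxidation should give the C14 aldehyde under neutral conditions compatible with the α-methylene lactone and the bromide.

Step 13
Reactants: 21 (1R,2S)-1-[(2R,3S)-3-[(2E)-5-bromo-3-methylpent-2-en-1-yl]-4-methylidene-5-oxooxolan-2-yl]-2-methyl-7-oxoheptyl acetate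
Product: 23 (1R,2S)-1-[(2R,3S)-3-[(2E)-5-bromo-3-methylpent-2-en-1-yl]-4-methylidene-5-oxooxolan-2-yl]-6-formyl-2-methylhept-6-en-1-yl acetate, via Mannich base 22 (not isolated)
Conditions: Eschenmoser's salt, i-Pr2NEt, CH2Cl2, rt
Reagents that add atoms: Eschenmoser's salt, N,N-dimethylmethyleneiminium iodide (C=[N+](C)C.[I-])
Why: Mannich reaction at the only enolisable α-position (C1) followed by β-elimination of dimethylamine (α-methylenation of an aldehyde) should install C15 and give the 2-alkylacrolein; the hindered base avoids quaternisation by the alkyl bromide.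

Step 14
Reactants: 23 (1R,2S)-1-[(2R,3S)-3-[(2E)-5-bromo-3-methylpent-2-en-1-yl]-4-methylidene-5-oxooxolan-2-yl]-6-formyl-2-methylhept-6-en-1-yl acetate
Product: 25 10,11-deoxy target (5S,6R,7R,8S,10E,14S): 14-membered carbocyclic dienol cis-fused to the α-methylene-γ-butyrolactone, via iodo enal 24 (not isolated)
Conditions: NaI, acetone, rt (filter, concentrate); then syringe-pump addition (12 h, final 2 mM) to CrCl2, (S)-i-Pr-oxazoline methanesulfonamide ligand (Kishi type), Et3N, CoPc (20 mol %), THF/MeCN, rt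
Reagents that add atoms: none
Why: Co(I), generated from CoPc by Cr(II), displaces the primary iodide at C13; the alkylcobalt(III) releases the C13 radical, which Cr(II) captures as a ligated alkylchromium(III) that adds 1,2 to the C14 aldehyde of the 2-alkylacrolein and gives the allylic alcohol as its chromium alkoxide. The closest known reaction type is the cobalt-catalysed, chromium(II)-mediated alkyl halide–aldehyde coupling (Takai–Utimoto, Nozaki–Hiyama–Kishi family) in its sulfonamide-ligand-controlled asymmetric form, used here intramolecularly in the way alkenyl- and allylchromium macrocyclisations serve for cembranoids. Only the 14-membered carbocycle is closed, in a 14-exo-trig mode (C13 attacks a carbonyl whose oxygen stays outside the ring). The new C14 stereocentre (S) should be set by the chiral sulfonamide ligand on chromium, which has to deliver C13 to the Si face of the aldehyde. The step needs 1,2- over 1,4-addition and aldehyde over lactone and acetate selectivity (both intrinsic to organochromium(III)), radical capture by excess Cr(II) faster than Giese addition to the enal or the α-methylene lactone (no 3- to 6-membered radical cyclisation is open to C13), and cyclisation over oligomerisation (pseudo-high dilution, with the cis-lactone and the E-alkene as turn elements).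

Step 15
Reactants: 25 10,11-deoxy target (5S,6R,7R,8S,10E,14S)
Product: 26 CNP0230083.1 (5S,6R,7R,8S,10R,11R,14S)
Conditions: Shi ketone (D-fructose-derived, 30 mol %), Oxone, K2CO3, Bu4NHSO4, MeCN/DMM/aq. buffer (pH 10.5), 0 °C
Reagents that add atoms: Oxone, potassium peroxymonosulfate ([K+].[O-]S(=O)(=O)OO)
Why: Shi asymmetric epoxidation: the chiral dioxirane should react only with the electron-rich trisubstituted C10=C11 alkene (the 1,1-disubstituted allylic alkene and the electron-poor α-methylene lactone are much slower) through a spiro transition state that gives the (10R,11R)-trans-epoxide with retention of the E-geometry.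

Compound list
1 | benzyloxyacetaldehyde | O=CCOCc1ccccc1 | starting material
2 | cis-2-butene | C/C=C\C | starting material
3 | (Z)-but-2-en-1-yl-bis(isopinocampheyl)borane, Ipc from (−)-α-pinene | C/C=C\CB([C@H]1C[C@H]2C[C@@H]([C@@H]1C)C2(C)C)[C@H]1C[C@H]2C[C@@H]([C@@H]1C)C2(C)C | intermediate
4 | (2R,3S)-1-(benzyloxy)-3-methylpent-4-en-2-ol | C=C[C@H](C)[C@@H](O)COCc1ccccc1 | intermediate
5 | tert-butyldimethyl(pent-4-en-1-yloxy)silane | C=CCCCO[Si](C)(C)C(C)(C)C | starting material
6 | (2R,3S,4E)-1-(benzyloxy)-8-[(tert-butyldimethylsilyl)oxy]-3-methyloct-4-en-2-ol | CC(C)(C)[Si](C)(C)OCCC/C=C/[C@H](C)[C@@H](O)COCc1ccccc1 | intermediate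
7 | (2R,3S)-8-[(tert-butyldimethylsilyl)oxy]-3-methyloctane-1,2-diol | CC(C)(C)[Si](C)(C)OCCCCC[C@H](C)[C@@H](O)CO | intermediate
8 | (2R,3S)-8-[(tert-butyldimethylsilyl)oxy]-2-hydroxy-3-methyloctanal | CC(C)(C)[Si](C)(C)OCCCCC[C@H](C)[C@@H](O)C=O | intermediate
9 | tert-butyl(but-3-yn-1-yloxy)dimethylsilane | C#CCCO[Si](C)(C)C(C)(C)C | starting material
10 | (E)-{4-[(tert-butyldimethylsilyl)oxy]-2-methylbut-1-en-1-yl}dimethylalane | C[Al](C)/C=C(\C)CCO[Si](C)(C)C(C)(C)C | intermediate
11 | (3E)-6-[(tert-butyldimethylsilyl)oxy]-4-methylhex-3-en-1-ol | OCC/C=C(\C)CCO[Si](C)(C)C(C)(C)C | intermediate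
12 | (3E)-6-[(tert-butyldimethylsilyl)oxy]-4-methylhex-3-enal | O=CC/C=C(\C)CCO[Si](C)(C)C(C)(C)C | intermediate
13 | methyl propiolate | C#CC(=O)OC | starting material
14 | [1-(methoxycarbonyl)ethenyl]diisobutylalane | C=C(C(=O)OC)[Al](CC(C)C)CC(C)C | intermediate
15 | methyl (5E)-8-[(tert-butyldimethylsilyl)oxy]-3-hydroxy-6-methyl-2-methylideneoct-5-enoate (racemic at C3) | C=C(C(=O)OC)C(O)C/C=C(\C)CCO[Si](C)(C)C(C)(C)C | intermediate
16 | methyl (2Z,5E)-8-bromo-2-(bromomethyl)-6-methylocta-2,5-dienoate | BrC/C(C(=O)OC)=C\C/C=C(\C)CCBr | intermediate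
17 | methyl (3S,4R,5R,6S)-3-[(2E)-5-bromo-3-methylpent-2-en-1-yl]-11-[(tert-butyldimethylsilyl)oxy]-4,5-dihydroxy-6-methyl-2-methylideneundecanoate | CC(C)(C)[Si](C)(C)OCCCCC[C@H](C)[C@@H](O)[C@H](O)[C@H](C(=C)C(=O)OC)C/C=C(\C)CCBr | intermediate
18 | (4S,5R)-4-[(2E)-5-bromo-3-methylpent-2-en-1-yl]-5-[(1R,2S)-7-[(tert-butyldimethylsilyl)oxy]-1-hydroxy-2-methylheptyl]-3-methylideneoxolan-2-one | CC(C)(C)[Si](C)(C)OCCCCC[C@H](C)[C@@H](O)[C@@H]1OC(=O)C(=C)[C@@H]1C/C=C(\C)CCBr | intermediate
19 | (1R,2S)-1-[(2R,3S)-3-[(2E)-5-bromo-3-methylpent-2-en-1-yl]-4-methylidene-5-oxooxolan-2-yl]-7-[(tert-butyldimethylsilyl)oxy]-2-methylheptyl acetate | CC(C)(C)[Si](C)(C)OCCCCC[C@H](C)[C@@H](OC(C)=O)[C@@H]1OC(=O)C(=C)[C@@H]1C/C=C(\C)CCBr | intermediate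
20 | (1R,2S)-1-[(2R,3S)-3-[(2E)-5-bromo-3-methylpent-2-en-1-yl]-4-methylidene-5-oxooxolan-2-yl]-7-hydroxy-2-methylheptyl acetate | OCCCCC[C@H](C)[C@@H](OC(C)=O)[C@@H]1OC(=O)C(=C)[C@@H]1C/C=C(\C)CCBr | intermediate
21 | (1R,2S)-1-[(2R,3S)-3-[(2E)-5-bromo-3-methylpent-2-en-1-yl]-4-methylidene-5-oxooxolan-2-yl]-2-methyl-7-oxoheptyl acetate | O=CCCCC[C@H](C)[C@@H](OC(C)=O)[C@@H]1OC(=O)C(=C)[C@@H]1C/C=C(\C)CCBr | intermediate
22 | (1R,2S)-1-[(2R,3S)-3-[(2E)-5-bromo-3-methylpent-2-en-1-yl]-4-methylidene-5-oxooxolan-2-yl]-6-[(dimethylamino)methyl]-2-methyl-7-oxoheptyl acetate (both epimers at chain C6) | O=CC(CN(C)C)CCC[C@H](C)[C@@H](OC(C)=O)[C@@H]1OC(=O)C(=C)[C@@H]1C/C=C(\C)CCBr | intermediate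
23 | (1R,2S)-1-[(2R,3S)-3-[(2E)-5-bromo-3-methylpent-2-en-1-yl]-4-methylidene-5-oxooxolan-2-yl]-6-formyl-2-methylhept-6-en-1-yl acetate | O=CC(=C)CCC[C@H](C)[C@@H](OC(C)=O)[C@@H]1OC(=O)C(=C)[C@@H]1C/C=C(\C)CCBr | intermediate
24 | (1R,2S)-6-formyl-1-[(2R,3S)-3-[(2E)-5-iodo-3-methylpent-2-en-1-yl]-4-methylidene-5-oxooxolan-2-yl]-2-methylhept-6-en-1-yl acetate | O=CC(=C)CCC[C@H](C)[C@@H](OC(C)=O)[C@@H]1OC(=O)C(=C)[C@@H]1C/C=C(\C)CCI | intermediate
25 | 10,11-deoxy target (5S,6R,7R,8S,10E,14S): 14-membered carbocycle with C1 exocyclic methylene; C6 acetate; E-C10=C11(Me); C14 hydroxyl; cis-fused C7/C8 α-methylene-γ-butyrolactone | C=C1CCC[C@H](C)[C@@H](OC(C)=O)[C@@H]2OC(=O)C(=C)[C@@H]2C/C=C(\C)CC[C@@H]1O | intermediate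
26 | CNP0230083.1 (5S,6R,7R,8S,10R,11R,14S): the 10,11-epoxide of 25 | C=C1CCC[C@H](C)[C@@H](OC(C)=O)[C@@H]2OC(=O)C(=C)[C@@H]2C[C@H]2O[C@]2(C)CC[C@@H]1O | target

Total step count: 15
Longest linear sequence: 11 steps (steps 1–4 and 9–15; the second branch, steps 5–8 and 9–15, is equally long)

Steps most likely to fail

Step 14 (key step). Facial selectivity at C14 may be poor if the conformation of the closing chain overrides the ligand, and the ligated alkylchromium may add slowly enough for oligomerisation to compete. Fallback: set out from 23, make the iodo enal 24 as before and close the ring without ligand (CrCl2, cat. vitamin B12, DMF, high dilution) to the C14-epimeric macrocyclic alcohols F1. Dess–Martin oxidation then gives the macrocyclic α-methylene ketone F2, and reduction with (R)-2-methyl-CBS-oxazaborolidine and catecholborane (toluene, −78 °C; alkenyl as the large group) should return to 25 with C14 (S) set by the reagent.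

Step 9. Chelation control may erode (attack from the wrong aldehyde face gives the C7 epimer), simple diastereoselection may be incomplete (trans-lactone), and the unprotected α-hydroxy aldehyde may oligomerise before it reacts.

Step 15. The dioxirane may meet a macrocycle whose exposed alkene face is mismatched with the catalyst, the allylic 1,1-disubstituted alkene or the carbinol may be oxidised in competition, and the acetate or lactone may suffer at pH 10.5. Fallback: set out from the acyclic alcohol 20 and carry out the Shi epoxidation there, where catalyst control on an unconstrained E-trisubstituted alkene is reliable, to give the epoxy alcohol F3. Dess–Martin oxidation gives the epoxy aldehyde F4, and Eschenmoser methylenation proceeds through the Mannich base F5 to the epoxy bromo enal F6. The same ligand-controlled Co/Cr ring closure is then applied directly to the bromide (vitamin B12 in place of NaI/CoPc, so that no iodide salt meets the epoxide) and closes the ring to 26.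

Further compounds
F1 | step 14 | C14-epimeric mixture of 25 | C=C1CCC[C@H](C)[C@@H](OC(C)=O)[C@@H]2OC(=O)C(=C)[C@@H]2C/C=C(\C)CCC1O
F2 | step 14 | macrocyclic α-methylene ketone (C14 ketone of 25) | C=C1CCC[C@H](C)[C@@H](OC(C)=O)[C@@H]2OC(=O)C(=C)[C@@H]2C/C=C(\C)CCC1=O
F3 | step 15 | (1R,2S)-1-[(2R,3S)-3-{[(2R,3R)-3-(2-bromoethyl)-3-methyloxiran-2-yl]methyl}-4-methylidene-5-oxooxolan-2-yl]-7-hydroxy-2-methylheptyl acetate | OCCCCC[C@H](C)[C@@H](OC(C)=O)[C@@H]1OC(=O)C(=C)[C@@H]1C[C@H]1O[C@]1(C)CCBr
F4 | step 15 | (1R,2S)-1-[(2R,3S)-3-{[(2R,3R)-3-(2-bromoethyl)-3-methyloxiran-2-yl]methyl}-4-methylidene-5-oxooxolan-2-yl]-2-methyl-7-oxoheptyl acetate | O=CCCCC[C@H](C)[C@@H](OC(C)=O)[C@@H]1OC(=O)C(=C)[C@@H]1C[C@H]1O[C@]1(C)CCBr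
F5 | step 15 | (1R,2S)-1-[(2R,3S)-3-{[(2R,3R)-3-(2-bromoethyl)-3-methyloxiran-2-yl]methyl}-4-methylidene-5-oxooxolan-2-yl]-6-[(dimethylamino)methyl]-2-methyl-7-oxoheptyl acetate | O=CC(CN(C)C)CCC[C@H](C)[C@@H](OC(C)=O)[C@@H]1OC(=O)C(=C)[C@@H]1C[C@H]1O[C@]1(C)CCBr
F6 | step 15 | (1R,2S)-1-[(2R,3S)-3-{[(2R,3R)-3-(2-bromoethyl)-3-methyloxiran-2-yl]methyl}-4-methylidene-5-oxooxolan-2-yl]-6-formyl-2-methylhept-6-en-1-yl acetate | O=CC(=C)CCC[C@H](C)[C@@H](OC(C)=O)[C@@H]1OC(=O)C(=C)[C@@H]1C[C@H]1O[C@]1(C)CCBr
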